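# Gnetulin by chirality-transferring allylsilane closure onto a quinone methide

## The problem

Gnetulin is a 1-benzylidene-2,3-diarylindane. In the numbering used here, C1 is the alkylidene ring carbon and C8 its exocyclic CH; C2 carries the 3,5-dihydroxyphenyl ring, C3 the 4-hydroxy-3-methoxyphenyl (guaiacyl) ring, and C3a–C7a are the benzo carbons with hydroxyls on C4 and C6. Read from the SMILES, C2 and C3 are both S with the two aryl groups trans, and C1=C8 is E, with the C8 guaiacyl cis to C2 and away from C7–H.

Only the five-membered ring has to be built, but every one of its carbons is aryl-substituted or part of an arene, so each ring bond joins crowded benzylic centres. The three stereo elements are coupled. C3 can follow C2, because trans is the less crowded arrangement. C2 lies next to the exocyclic alkene, so it can be set by an allylic transposition that creates that alkene in the same event. One stereo element made by catalysis can therefore control all three.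

Of the six phenolic oxygens, two are methyl ethers, so the four resorcinol hydroxyls and the two guaiacyl hydroxyls need protecting groups that can be removed while the methyl ethers stay. The finished skeleton is fragile. C2–H is doubly benzylic and allylic, the exocyclic stilbene can migrate into the ring or be captured by the C2 resorcinol ring under strong acid, and the electron-rich arenes oxidise easily.

Two features of the structure make the key step possible. C3 carries a para-hydroxyaryl group, so it is the exocyclic carbon of a para-quinone methide, a latent diarylmethyl cation. The C1=C8 double bond beside C2 is exactly where an allylsilane leaves its alkene after reacting through C2, with silicon having sat on C8.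

## Retrosynthesis

**23 to 22 (five O–isopropyl bonds).** Gnetulin 23 is traced to its penta-isopropyl ether 22, in which only the C3 guaiacyl hydroxyl is free. Isopropyl is chosen over benzyl, whose hydrogenolysis would reduce the alkene, and over silyl, whose fluoride removal would threaten an allylic C–Si bond earlier in the route. BCl3 cleaves isopropyl aryl ethers and leaves methyl ethers. The forward step must only be kept cold enough to spare the stilbene.

**22 to 21 and 20 (the C2–C3 ring bond).** Cutting C2–C3 opens the only ring and removes both stereocentres. The precursor is quinone methide 21, formed in the flask from para-hydroxybenzhydrol 20, with an allylsilane whose silicon is on C8. Cutting C3–C3a or C1–C7a instead would leave both stereocentres to be made in an open chain. Cutting C1=C8 would need a late olefination of a hindered, enolisable indanone. The forward reaction has three requirements: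
- C2, not an arene carbon, attacks C3.
- Silicon leaves anti to the new bond.
- The C8 aryl sits over the C1=C2 bond and not against the fused ring.

The stereochemical analysis of this closure gives a clear demand on the precursor: silicon-bearing C8 must be R, and the C1=C2 bond must have the two aryl rings cis (E by the sequence rule). With that geometry the only group cis to C8 is the small C2–H.

**20 to 15 and 18 (the C3–aryl bond).** The carbinol is cut to aldehyde 15 and aryllithium 18, made from silyl ether 17 of 4-bromo-2-methoxyphenol 16. Adding the guaiacyl unit last keeps the acid-sensitive para-hydroxybenzhydrol out of all earlier steps. The trimethylsilyl ether falls off under mild base, so fluoride is not needed. The carbinol configuration is irrelevant.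

**15 to 14 and 8 (the C1–C7a bond).** The aryl–alkenyl bond is cut to alkenyl bromide 14 and ortho-formyl arylboronate 8. A Suzuki–Miyaura coupling replaces bromine with retention, so the alkene geometry of 15 is inherited from 14 and not decided by an equilibrium. An enolate-based alternative (α-arylation of a β-silyl ketone, enol sulfonate, reduction) was set aside, because nothing in the substrate controls the geometry of a tetrasubstituted enolate. The boronate carries the free aldehyde, which saves a protection and deprotection.

**14 to 5 and 13 (the C1–C8 bond).** Bromide 14 is cut to 1,1-dibromoalkene 5 and the racemic benzylic zinc reagent 13, made from chloride 12. This one coupling must do two things: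
- Palladium inserts into the C–Br bond trans to the aryl group of 5, which places C8 trans to the 3,5-diisopropoxyphenyl ring.
- A chiral palladium catalyst selects one enantiomer of the rapidly inverting organozinc, which sets C8.

The order of the two couplings is fixed by this site preference: the silyl-bearing carbon must enter first.

**Building blocks.** Chloride 12 comes from carbinol 11, the silyl adduct of O-isopropylvanillin 10, made from vanillin 9. Dibromoalkene 5 comes from aldehyde 4, and boronate 8 from bromoaldehyde 7. Both derive from one intermediate, 1-bromo-3,5-diisopropoxybenzene 2, made from 5-bromoresorcinol 1.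

## Roads not taken

**Alternative 1: Danheiser benzannulation.**
- Cut: the benzo ring (C7–C7a, C4–C5, C6–C7, C3a–C4).
- Forward step: irradiation of cyclopentenyl diazoketone A2 gives a vinylketene by Wolff rearrangement. The ketene adds (triisopropylsilyloxy)acetylene A3 and, after ring opening and six-electron closure, aromatises to phenol A1.
- Merits: the fused arene appears with its two oxygens already differentiated, and no cation is generated next to electron-rich rings. In that respect it is safer than the chosen closure.
- Weak points: A2 must already contain the trans C2/C3 stereocentres and the E alkylidene, so the hard part of the molecule is left unsolved and only moved to a cyclopentene with no aromatic ring to help build it. Irradiation of a stilbene-type chromophore also risks E/Z scrambling.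
- Comparison: the chosen plan creates ring, both stereocentres and the alkene in one step from arene building blocks. Against the cleaner aromatic chemistry of this road it sets a much shorter sequence.

**Alternative 2: enantioselective reductive Heck cyclisation.**
- Cut: C3–C3a.
- Forward step: Pd(OAc)2 with a chiral bisphosphine and an amine reductant converts bromochalcone A5 into indanone A4. Zerovalent palladium inserts into C3a–Br, the arylpalladium adds to C3, and C2 is protonated.
- Merits: this reaction type is established for 2′-halochalcones with high enantioselectivity, a firmer footing than the chosen key step. C2 is epimerisable and relaxes to trans.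
- Weak points: the enone here is α-aryl substituted and the C–Br bond is flanked by an isopropoxy and an acyl group. The product still lacks C8: the hindered, enolisable ketone A4 must be olefinated to an exocyclic E-benzylidene without drift of the double bond into the ring and without loss of C2.
- Comparison: this road has the better-precedented asymmetric step. The chosen plan sets against it that position and geometry of the alkene are fixed by silicon in the ring-forming step, with no late olefination.

**Alternative 3: reductive 5-exo-dig Heck closure.**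
- Cut: C1–C7a.
- Forward step: zerovalent palladium from Pd(OAc)2 and PPh3 inserts into the C7a–Br bond of alkyne A7, adds syn across C1≡C8, and HCO2Na replaces palladium by hydrogen to give A6.
- Merits: syn addition guarantees the E alkene, which is as good as or better than the conformational control the chosen plan relies on. The reaction type is well known and needs no Lewis acid.
- Weak points: the closure creates no stereocentre. A7 must be made with both stereocentres as an open-chain 1,2-diaryl array whose C2–H is benzylic and propargylic, and no short catalytic route to that array is evident.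
- Comparison: the chosen plan sets against the secure alkene geometry of this road that one easily made C–Si stereocentre is converted into C2 and C3 during ring closure.

Key step: step 13

Remark on the chemistry: the carbinol configuration of 19 and 20 and the geometry of the exocyclic bond of 21 are uncontrolled and left open in the SMILES, since both disappear in step 13; the sense of induction in step 9 is assigned by analogy with couplings of the parent α-silylbenzyl nucleophile and must be confirmed.

## Route

Step 1
Reactants: 1 5-bromoresorcinol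
Product: 2 1-bromo-3,5-diisopropoxybenzene
Conditions: 2-bromopropane, K2CO3, DMF, 70 °C
Reagents that add atoms: 2-bromopropane, CC(C)Br
Why: Williamson etherification of both phenols; isopropyl ethers survive the organometallic, palladium and BF3 steps and are cleaved at the end by BCl3 without loss of the methyl ethers.

Step 2
Reactants: 2 1-bromo-3,5-diisopropoxybenzene
Product: 4 3,5-diisopropoxybenzaldehyde, via 3,5-diisopropoxyphenyllithium 3 (not isolated)
Conditions: n-BuLi, THF, −78 °C; DMF; aq NH4Cl
Reagents that add atoms: N,N-dimethylformamide, CN(C)C=O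
Why: Bromine–lithium exchange followed by Bouveault formylation; the meta alkoxy groups are inert at −78 °C.

Step 3
Reactants: 4 3,5-diisopropoxybenzaldehyde
Product: 5 1-(2,2-dibromoethenyl)-3,5-diisopropoxybenzene
Conditions: CBr4, PPh3, CH2Cl2, 0 °C
Reagents that add atoms: carbon tetrabromide, BrC(Br)(Br)Br
Why: Ramirez dibromo-olefination (first half of the Corey–Fuchs sequence) gives the 1,1-dibromoalkene whose two C–Br bonds differ in reactivity by their position relative to the aryl group.

Step 4
Reactants: 2 1-bromo-3,5-diisopropoxybenzene
Product: 7 2-bromo-4,6-diisopropoxybenzaldehyde, via aryl iminium salt 6 (not isolated)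
Conditions: POCl3, DMF, 0 → 80 °C; then H2O
Reagents that add atoms: N,N-dimethylformamide, CN(C)C=O; water, O
Why: Vilsmeier–Haack formylation; the position next to bromine is ortho and para to the two alkoxy groups and less hindered than the site between the two isopropoxy groups, and the iminium salt is hydrolysed on work-up.

Step 5
Reactants: 7 2-bromo-4,6-diisopropoxybenzaldehyde
Product: 8 2,4-diisopropoxy-6-(4,4,5,5-tetramethyl-1,3,2-dioxaborolan-2-yl)benzaldehyde
Conditions: B2pin2, Pd(dppf)Cl2, KOAc, 1,4-dioxane, 85 °C
Reagents that add atoms: bis(pinacolato)diboron, CC1(C)OB(OC1(C)C)B1OC(C)(C)C(C)(C)O1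
Why: Miyaura borylation; the ortho formyl group speeds oxidative addition and acetate is too weak a base to harm the aldehyde.

Step 6
Reactants: 9 vanillin
Product: 10 4-isopropoxy-3-methoxybenzaldehyde
Conditions: 2-bromopropane, K2CO3, DMF, 70 °C
Reagents that add atoms: 2-bromopropane, CC(C)Br
Why: Williamson etherification of the single phenol.

Step 7
Reactants: 10 4-isopropoxy-3-methoxybenzaldehyde
Product: 11 racemic [dimethyl(phenyl)silyl](4-isopropoxy-3-methoxyphenyl)methanol
Conditions: PhMe2Si–Bpin, CuCl (5 mol %), 1,3-bis(2,6-diisopropylphenyl)imidazolium chloride (5 mol %), NaOt-Bu (12 mol %), THF, 0 °C; MeOH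
Reagents that add atoms: dimethyl(phenyl)silylboronic acid pinacol ester, C[Si](C)(c1ccccc1)B1OC(C)(C)C(C)(C)O1
Why: Copper-catalysed 1,2-addition of the silyl group of a silylboronate to an aldehyde; O-borylation of the copper alkoxide prevents Brook rearrangement and methanol releases the carbinol. The racemate suffices because C8 is set in step 9.

Step 8
Reactants: 11 racemic [dimethyl(phenyl)silyl](4-isopropoxy-3-methoxyphenyl)methanol
Product: 12 racemic [chloro(4-isopropoxy-3-methoxyphenyl)methyl]dimethyl(phenyl)silane
Conditions: SOCl2, 2,6-lutidine, CH2Cl2, −20 → 0 °C; used crude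
Reagents that add atoms: thionyl chloride, O=S(Cl)Cl
Why: Deoxychlorination of an electron-rich benzylic alcohol through its chlorosulfite; the hindered base takes up HCl so the C–Si bond is not cleaved, and the ionisable chloride is carried on without chromatography.

Step 9
Reactants: 12 racemic [chloro(4-isopropoxy-3-methoxyphenyl)methyl]dimethyl(phenyl)silane; 5 1-(2,2-dibromoethenyl)-3,5-diisopropoxybenzene
Product: 14 (R,Z)-[2-bromo-3-(3,5-diisopropoxyphenyl)-1-(4-isopropoxy-3-methoxyphenyl)prop-2-en-1-yl]dimethyl(phenyl)silane, via benzylic zinc chloride 13 (not isolated)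
Conditions: Zn dust, LiCl, THF, 25 °C; then 5, PdCl2[(S)-(R)-PPFA] (2 mol %), THF, 0 °C
Reagents that add atoms: none
Why: Zinc inserts into the benzylic C–Cl bond, and the secondary benzylic zinc reagent inverts faster than it couples, so the palladium complex of the ferrocenyl aminophosphine PPFA, (S)-N,N-dimethyl-1-[(R)-2-(diphenylphosphino)ferrocenyl]ethylamine, selects one enantiomer at transmetalation (asymmetric Negishi coupling as a dynamic kinetic resolution) and sets C8 as R. Oxidative addition takes the C–Br bond trans to the aryl group of the 1,1-dibromoalkene, as is general for such substrates, so C8 ends trans to the 3,5-diisopropoxyphenyl ring and the remaining bromine cis to it (Z).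

Step 10
Reactants: 14 (R,Z)-[2-bromo-3-(3,5-diisopropoxyphenyl)-1-(4-isopropoxy-3-methoxyphenyl)prop-2-en-1-yl]dimethyl(phenyl)silane; 8 2,4-diisopropoxy-6-(4,4,5,5-tetramethyl-1,3,2-dioxaborolan-2-yl)benzaldehyde
Product: 15 2-[(1E,3R)-1-(3,5-diisopropoxyphenyl)-3-[dimethyl(phenyl)silyl]-3-(4-isopropoxy-3-methoxyphenyl)prop-1-en-2-yl]-4,6-diisopropoxybenzaldehyde
Conditions: Pd(OAc)2, SPhos, K3PO4, THF–H2O, 45 °C
Reagents that add atoms: none
Why: Suzuki–Miyaura coupling with retention at the alkenyl bromide places the fused-ring aryl cis to the 3,5-diisopropoxyphenyl group and completes the E allylsilane; the bulky biaryl phosphine is chosen because both partners are hindered, and the C8 stereocentre is not involved.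

Step 11
Reactants: 16 4-bromo-2-methoxyphenol
Product: 17 (4-bromo-2-methoxyphenoxy)trimethylsilane
Conditions: (Me3Si)2NH, cat. Me3SiCl, 80 °C; distil
Reagents that add atoms: hexamethyldisilazane, C[Si](C)(C)N[Si](C)(C)C
Why: O-silylation masks the acidic phenol for the lithiation; the trimethylsilyl ether is removed again in the work-up of step 12.

Step 12
Reactants: 17 (4-bromo-2-methoxyphenoxy)trimethylsilane; 15 2-[(1E,3R)-1-(3,5-diisopropoxyphenyl)-3-[dimethyl(phenyl)silyl]-3-(4-isopropoxy-3-methoxyphenyl)prop-1-en-2-yl]-4,6-diisopropoxybenzaldehyde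
Product: 20 {2-[(1E,3R)-1-(3,5-diisopropoxyphenyl)-3-[dimethyl(phenyl)silyl]-3-(4-isopropoxy-3-methoxyphenyl)prop-1-en-2-yl]-4,6-diisopropoxyphenyl}(4-hydroxy-3-methoxyphenyl)methanol (both carbinol epimers), via aryllithium 18 (not isolated), via silyl ether alkoxide 19 (not isolated)
Conditions: 17, n-BuLi, THF, −78 °C; then 15, −78 → −40 °C; aq NH4Cl; K2CO3, MeOH, 0 °C
Reagents that add atoms: none
Why: Bromine–lithium exchange para to the silyloxy group and 1,2-addition of the aryllithium to the hindered aldehyde; the new carbinol centre forms without control and is erased in step 13. Carbonate in methanol removes the aryl trimethylsilyl ether without fluoride, which would endanger the allylic and benzylic C–Si bond at C8.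

Step 13
Reactants: 20 {2-[(1E,3R)-1-(3,5-diisopropoxyphenyl)-3-[dimethyl(phenyl)silyl]-3-(4-isopropoxy-3-methoxyphenyl)prop-1-en-2-yl]-4,6-diisopropoxyphenyl}(4-hydroxy-3-methoxyphenyl)methanol
Product: 22 4-[(1S,2S,3E)-2-(3,5-diisopropoxyphenyl)-3-(4-isopropoxy-3-methoxybenzylidene)-5,7-diisopropoxy-2,3-dihydro-1H-inden-1-yl]-2-methoxyphenol (gnetulin penta-O-isopropyl ether with the C3 guaiacyl hydroxyl free), via para-quinone methide 21 (not isolated)
Conditions: BF3·OEt2 (2.2 equiv), CH2Cl2, −78 → −30 °C; aq NaHCO3
Reagents that add atoms: none
Why: Proposed new method: BF3·OEt2 ionises the para-hydroxybenzhydrol 20 to the boron-bound quinone methide 21, whose exocyclic carbon C3 is a stabilised diarylmethyl cation held over the C1=C2 bond by the ortho link; the closest known reaction types are the Lewis acid 1,6-allylation of para-quinone methides by allylsilanes, the Hosomi–Sakurai capture of diarylmethyl cations, and the acid-induced five-membered closure of ortho-styryl diarylmethyl cations. C2 attacks C3 in a cationic 5-endo-trig closure that forms the only new ring; the charge developing at C1 is stabilised by the C8–Si bond and the silyl group then leaves, so the double bond can only appear at C1=C8, and the quinone methide rearomatises to the free phenol. C2 is controlled by the C8–Si stereocentre: the C–Si bond stands anti to the incoming C3 (anti SE2′), and of the two such conformers the one with the C8 aryl over the C1=C2 bond, next to the small C2–H, is preferred to the one that presses this aryl against the fused ring, so (R)-C8 gives (S)-C2 and the E alkene together. C3 is controlled by C2: in the closing transition state the quinone methide turns its guaiacyl ring anti to the C2 aryl, which gives the trans (2S,3S) indane, also the less strained diastereomer. The step needs chemoselectivity for the allylsilane over Friedel–Crafts attack by the electron-rich rings and over protodesilylation; the silicon-activated alkene lies closer to C3 than any ring carbon, the reactive ring positions are flanked by isopropoxy groups, and low temperature without protic acid protects the C–Si bond.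

Step 14
Reactants: 22 4-[(1S,2S,3E)-2-(3,5-diisopropoxyphenyl)-3-(4-isopropoxy-3-methoxybenzylidene)-5,7-diisopropoxy-2,3-dihydro-1H-inden-1-yl]-2-methoxyphenol
Product: 23 gnetulin, (2S,3S)-1-[(E)-(4-hydroxy-3-methoxyphenyl)methylidene]-2-(3,5-dihydroxyphenyl)-3-(4-hydroxy-3-methoxyphenyl)indane-4,6-diol
Conditions: BCl3 (1 M in CH2Cl2, excess), CH2Cl2, −78 → 0 °C; MeOH, then H2O
Reagents that add atoms: none
Why: BCl3 cleaves secondary alkyl aryl ethers through the isopropyl cation far faster than methyl ethers, so the five isopropyl groups leave as 2-chloropropane and both methoxy groups stay. The mixture is kept at or below 0 °C and quenched cold so that the exocyclic double bond neither migrates into the ring nor is attacked by the C2 ring; no stereocentre is touched.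

## Compound list

1 | 5-bromoresorcinol | Oc1cc(O)cc(Br)c1 | starting material
2 | 1-bromo-3,5-diisopropoxybenzene | CC(C)Oc1cc(Br)cc(OC(C)C)c1 | intermediate
3 | 3,5-diisopropoxyphenyllithium | [Li]c1cc(OC(C)C)cc(OC(C)C)c1 | intermediate
4 | 3,5-diisopropoxybenzaldehyde | O=Cc1cc(OC(C)C)cc(OC(C)C)c1 | intermediate
5 | 1-(2,2-dibromoethenyl)-3,5-diisopropoxybenzene | BrC(Br)=Cc1cc(OC(C)C)cc(OC(C)C)c1 | intermediate
6 | [(2-bromo-4,6-diisopropoxyphenyl)methylidene]dimethylammonium dichlorophosphate | CC(C)Oc1cc(Br)c(C=[N+](C)C)c(OC(C)C)c1.[O-]P(=O)(Cl)Cl | intermediate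
7 | 2-bromo-4,6-diisopropoxybenzaldehyde | O=Cc1c(Br)cc(OC(C)C)cc1OC(C)C | intermediate
8 | 2,4-diisopropoxy-6-(4,4,5,5-tetramethyl-1,3,2-dioxaborolan-2-yl)benzaldehyde | O=Cc1c(OC(C)C)cc(OC(C)C)cc1B1OC(C)(C)C(C)(C)O1 | intermediate
9 | vanillin | COc1cc(C=O)ccc1O | starting material
10 | 4-isopropoxy-3-methoxybenzaldehyde | COc1cc(C=O)ccc1OC(C)C | intermediate
11 | racemic [dimethyl(phenyl)silyl](4-isopropoxy-3-methoxyphenyl)methanol | COc1cc(C(O)[Si](C)(C)c2ccccc2)ccc1OC(C)C | intermediate
12 | racemic [chloro(4-isopropoxy-3-methoxyphenyl)methyl]dimethyl(phenyl)silane | COc1cc(C(Cl)[Si](C)(C)c2ccccc2)ccc1OC(C)C | intermediate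
13 | racemic chloro{[dimethyl(phenyl)silyl](4-isopropoxy-3-methoxyphenyl)methyl}zinc | COc1cc(C([Zn]Cl)[Si](C)(C)c2ccccc2)ccc1OC(C)C | intermediate
14 | (R,Z)-[2-bromo-3-(3,5-diisopropoxyphenyl)-1-(4-isopropoxy-3-methoxyphenyl)prop-2-en-1-yl]dimethyl(phenyl)silane | C[Si](C)(c1ccccc1)[C@H](c1ccc(OC(C)C)c(OC)c1)/C(Br)=C/c1cc(OC(C)C)cc(OC(C)C)c1 | intermediate
15 | 2-[(1E,3R)-1-(3,5-diisopropoxyphenyl)-3-[dimethyl(phenyl)silyl]-3-(4-isopropoxy-3-methoxyphenyl)prop-1-en-2-yl]-4,6-diisopropoxybenzaldehyde | C[Si](C)(c1ccccc1)[C@H](c1ccc(OC(C)C)c(OC)c1)/C(=C/c1cc(OC(C)C)cc(OC(C)C)c1)c1cc(OC(C)C)cc(OC(C)C)c1C=O | intermediate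
16 | 4-bromo-2-methoxyphenol | COc1cc(Br)ccc1O | starting material
17 | (4-bromo-2-methoxyphenoxy)trimethylsilane | COc1cc(Br)ccc1O[Si](C)(C)C | intermediate
18 | [3-methoxy-4-(trimethylsilyloxy)phenyl]lithium | [Li]c1ccc(O[Si](C)(C)C)c(OC)c1 | intermediate
19 | lithium alkoxide of the O-trimethylsilyl benzhydrol (carbinol epimers; 20 with the phenol as its trimethylsilyl ether) | C[Si](C)(c1ccccc1)[C@H](c1ccc(OC(C)C)c(OC)c1)/C(=C/c1cc(OC(C)C)cc(OC(C)C)c1)c1cc(OC(C)C)cc(OC(C)C)c1C(O[Li])c1ccc(O[Si](C)(C)C)c(OC)c1 | intermediate
20 | {2-[(1E,3R)-1-(3,5-diisopropoxyphenyl)-3-[dimethyl(phenyl)silyl]-3-(4-isopropoxy-3-methoxyphenyl)prop-1-en-2-yl]-4,6-diisopropoxyphenyl}(4-hydroxy-3-methoxyphenyl)methanol (carbinol epimers) | C[Si](C)(c1ccccc1)[C@H](c1ccc(OC(C)C)c(OC)c1)/C(=C/c1cc(OC(C)C)cc(OC(C)C)c1)c1cc(OC(C)C)cc(OC(C)C)c1C(O)c1ccc(O)c(OC)c1 | intermediate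
21 | 4-({2-[(1E,3R)-1-(3,5-diisopropoxyphenyl)-3-[dimethyl(phenyl)silyl]-3-(4-isopropoxy-3-methoxyphenyl)prop-1-en-2-yl]-4,6-diisopropoxyphenyl}methylidene)-2-methoxycyclohexa-2,5-dien-1-one | C[Si](C)(c1ccccc1)[C@H](c1ccc(OC(C)C)c(OC)c1)/C(=C/c1cc(OC(C)C)cc(OC(C)C)c1)c1cc(OC(C)C)cc(OC(C)C)c1C=C1C=CC(=O)C(OC)=C1 | intermediate
22 | 4-[(1S,2S,3E)-2-(3,5-diisopropoxyphenyl)-3-(4-isopropoxy-3-methoxybenzylidene)-5,7-diisopropoxy-2,3-dihydro-1H-inden-1-yl]-2-methoxyphenol | COc1cc(/C=C2/c3cc(OC(C)C)cc(OC(C)C)c3[C@H](c3ccc(O)c(OC)c3)[C@H]2c2cc(OC(C)C)cc(OC(C)C)c2)ccc1OC(C)C | intermediate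
23 | gnetulin, (2S,3S)-1-[(E)-(4-hydroxy-3-methoxyphenyl)methylidene]-2-(3,5-dihydroxyphenyl)-3-(4-hydroxy-3-methoxyphenyl)indane-4,6-diol | COc1cc(/C=C2/c3cc(O)cc(O)c3[C@H](c3ccc(O)c(OC)c3)[C@H]2c2cc(O)cc(O)c2)ccc1O | target

## Step count and least certain steps

Total step count: 14. Longest linear sequence: 8 steps (1 → 2 → 4 → 5 → 14 → 15 → 20 → 22 → 23, or equally 9 → 10 → 11 → 12 → 14 onward).

**Step 13 (key step, new method).** Three processes can compete with the 5-endo closure:
- Friedel–Crafts closure of the 3,5-diisopropoxyphenyl ring, which stands cis to the fused ring, onto C3 to give a seven-membered ring.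
- Oligomerisation of the unhindered quinone methide through its phenoxide.
- Protodesilylation before carbon–carbon bond formation.

The fallback avoids the free quinone methide and uses the known capture of a para-alkoxy diarylmethyl cation by an allylsilane. It sets out from 15 and 16 and returns at 23. Phenol 16 is alkylated with 2-bromopropane and K2CO3 to 4-bromo-1-isopropoxy-2-methoxybenzene F1. Bromine–lithium exchange gives (4-isopropoxy-3-methoxyphenyl)lithium F2, which adds to 15 to give the hexa-isopropyl benzhydrol F3. Ionisation with BF3·OEt2 at −78 °C should close the ring in the same stereochemical sense to gnetulin hexa(isopropyl ether) F4, and BCl3 then removes all six isopropyl groups to give 23.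

**Step 9.** The alkenyl partner carries a geminal bromine that simple alkenyl bromides lack, and the aryl ring of the nucleophile is electron-rich. Both may erode the enantiomer selection at transmetalation. Double coupling or dehydrobromination to an alkyne may also intervene. If the sense of induction is opposite, the other ligand antipode is used. If the selectivity is insufficient, the fallback gives up asymmetric catalysis. From 12 and 5, the same zinc reagent is coupled with the achiral catalyst PdCl2(DPEphos) to the racemic (Z)-bromide F5. F5 is resolved by preparative chromatography on a chiral stationary phase, which returns the route at 14.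

**Step 10.** Protodeboronation of the ortho-formyl, electron-rich boronate may outrun transmetalation to the crowded alkenylpalladium intermediate. The fallback changes the nucleophile and masks the aldehyde. From 7, acetalisation with ethylene glycol and TsOH gives 2-(2-bromo-4,6-diisopropoxyphenyl)-1,3-dioxolane F6. Bromine–lithium exchange gives [2-(1,3-dioxolan-2-yl)-3,5-diisopropoxyphenyl]lithium F7, and ZnCl2 converts it into the arylzinc chloride F8. Negishi coupling of F8 with 14 under Pd(t-Bu3P)2 gives the dioxolane of 15, F9. Mild hydrolysis with pyridinium tosylate in wet acetone returns the route at 15.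

**Step 12.** Addition to the doubly ortho-substituted, electron-rich aldehyde may be slow. The aryllithium may then act as a base at the C8–H, which would erode the stereocentre, or the silyl ether may be attacked at silicon. The fallback avoids strongly basic reagents and the protecting group. From 15, commercially available 2-methoxy-4-(4,4,5,5-tetramethyl-1,3,2-dioxaborolan-2-yl)phenol is added under [RhCl(cod)]2 and P(t-Bu)3 in aqueous dioxane (rhodium-catalysed 1,2-addition of an arylboron reagent to an aldehyde). This gives 20 directly and makes no new compound.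

## Further compounds

F1 | step 13 | 4-bromo-1-isopropoxy-2-methoxybenzene | COc1cc(Br)ccc1OC(C)C
F2 | step 13 | (4-isopropoxy-3-methoxyphenyl)lithium | [Li]c1ccc(OC(C)C)c(OC)c1
F3 | step 13 | {2-[(1E,3R)-1-(3,5-diisopropoxyphenyl)-3-[dimethyl(phenyl)silyl]-3-(4-isopropoxy-3-methoxyphenyl)prop-1-en-2-yl]-4,6-diisopropoxyphenyl}(4-isopropoxy-3-methoxyphenyl)methanol (carbinol epimers) | C[Si](C)(c1ccccc1)[C@H](c1ccc(OC(C)C)c(OC)c1)/C(=C/c1cc(OC(C)C)cc(OC(C)C)c1)c1cc(OC(C)C)cc(OC(C)C)c1C(O)c1ccc(OC(C)C)c(OC)c1
F4 | step 13 | gnetulin hexa(isopropyl ether) | COc1cc(/C=C2/c3cc(OC(C)C)cc(OC(C)C)c3[C@H](c3ccc(OC(C)C)c(OC)c3)[C@H]2c2cc(OC(C)C)cc(OC(C)C)c2)ccc1OC(C)C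
F5 | step 9 | racemic (Z)-[2-bromo-3-(3,5-diisopropoxyphenyl)-1-(4-isopropoxy-3-methoxyphenyl)prop-2-en-1-yl]dimethyl(phenyl)silane | C[Si](C)(c1ccccc1)C(c1ccc(OC(C)C)c(OC)c1)/C(Br)=C/c1cc(OC(C)C)cc(OC(C)C)c1
F6 | step 10 | 2-(2-bromo-4,6-diisopropoxyphenyl)-1,3-dioxolane | CC(C)Oc1cc(Br)c(C2OCCO2)c(OC(C)C)c1
F7 | step 10 | [2-(1,3-dioxolan-2-yl)-3,5-diisopropoxyphenyl]lithium | [Li]c1cc(OC(C)C)cc(OC(C)C)c1C1OCCO1
F8 | step 10 | chloro[2-(1,3-dioxolan-2-yl)-3,5-diisopropoxyphenyl]zinc | Cl[Zn]c1cc(OC(C)C)cc(OC(C)C)c1C1OCCO1
F9 | step 10 | 2-{2-[(1E,3R)-1-(3,5-diisopropoxyphenyl)-3-[dimethyl(phenyl)silyl]-3-(4-isopropoxy-3-methoxyphenyl)prop-1-en-2-yl]-4,6-diisopropoxyphenyl}-1,3-dioxolane | C[Si](C)(c1ccccc1)[C@H](c1ccc(OC(C)C)c(OC)c1)/C(=C/c1cc(OC(C)C)cc(OC(C)C)c1)c1cc(OC(C)C)cc(OC(C)C)c1C1OCCO1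
F0 | step 12 | none | none
A1 | alternative 1 | gnetulin tetra(isopropyl ether) 6-O-triisopropylsilyl ether with free 4-hydroxyl | COc1cc(/C=C2/c3cc(O[Si](C(C)C)(C(C)C)C(C)C)cc(O)c3[C@H](c3ccc(OC(C)C)c(OC)c3)[C@H]2c2cc(OC(C)C)cc(OC(C)C)c2)ccc1OC(C)C
A2 | alternative 1 | 2-diazo-1-[(3S,4S,5E)-4-(3,5-diisopropoxyphenyl)-3-(4-isopropoxy-3-methoxyphenyl)-5-(4-isopropoxy-3-methoxybenzylidene)cyclopent-1-en-1-yl]ethan-1-one | COc1cc(/C=C2/C(C(=O)C=[N+]=[N-])=C[C@H](c3ccc(OC(C)C)c(OC)c3)[C@H]2c2cc(OC(C)C)cc(OC(C)C)c2)ccc1OC(C)C
A3 | alternative 1 | (triisopropylsilyloxy)acetylene | C#CO[Si](C(C)C)(C(C)C)C(C)C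
A4 | alternative 2 | (2S,3S)-2-(3,5-diisopropoxyphenyl)-3-(4-isopropoxy-3-methoxyphenyl)-4,6-diisopropoxyindan-1-one | O=C1c2cc(OC(C)C)cc(OC(C)C)c2[C@H](c2ccc(OC(C)C)c(OC)c2)[C@H]1c1cc(OC(C)C)cc(OC(C)C)c1
A5 | alternative 2 | (E)-1-(2-bromo-3,5-diisopropoxyphenyl)-2-(3,5-diisopropoxyphenyl)-3-(4-isopropoxy-3-methoxyphenyl)prop-2-en-1-one | O=C(c1cc(OC(C)C)cc(OC(C)C)c1Br)/C(=C/c1ccc(OC(C)C)c(OC)c1)c1cc(OC(C)C)cc(OC(C)C)c1
A6 | alternative 3 | gnetulin hexa(isopropyl ether) | COc1cc(/C=C2/c3cc(OC(C)C)cc(OC(C)C)c3[C@H](c3ccc(OC(C)C)c(OC)c3)[C@H]2c2cc(OC(C)C)cc(OC(C)C)c2)ccc1OC(C)C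
A7 | alternative 3 | 1-bromo-2-[(1S,2S)-2-(3,5-diisopropoxyphenyl)-1,4-bis(4-isopropoxy-3-methoxyphenyl)but-3-yn-1-yl]-3,5-diisopropoxybenzene | CC(C)Oc1cc(Br)c([C@H](c2ccc(OC(C)C)c(OC)c2)[C@H](C#Cc2ccc(OC(C)C)c(OC)c2)c2cc(OC(C)C)cc(OC(C)C)c2)c(OC(C)C)c1
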